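**Plan**
- Retrosynthetic cuts: first both C–C bonds of the methylene bridge (C8 of chromene ring B and C6 of the ring A triketone), then the C6–acyl bond of ring B, then the three pyran bonds C8a–O1, C4a–C4 and O1–C2.
- Enabling feature: in ring B the pyran oxygen and the vinylic carbon C4 sit on adjacent ring carbons (C8a, C4a). C4a has an oxygen-bearing neighbour (C5), while C8a is flanked only by C8, which is CH until the bridge is made. A 3-alkoxybenzyne delivers exactly this pattern when it takes up the C=O of an enal.
- Ring B, forward: phloroglucinol → bis-acetal phenol → ortho-silylaryl triflate → aryne + 3-methylbut-2-enal → 2,2-dimethyl-2H-chromene (the only ring closure of the route) → C6 isobutyrylation → free diol.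
- Ring A, forward: phloroglucinol → isobutyrylphloroglucinol → geminal C-dimethylation to the dearomatised triketone. Formaldehyde joins ring A and ring B last.
- Stereochemistry: the target has no stereocentre and no stereogenic double bond. The one stereocentre that appears (the benzoxete carbon) is transient and racemic.

Key step: step 5

Remark: ring A is written as the enol tautomer of the target SMILES; the other enol forms of this β-triketone are the same compound.

**Step 1**
Reactants: 1 phloroglucinol
Product: 3 3,5-bis(methoxymethoxy)phenol, via mono-ether 2 (not isolated)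
Conditions: NaH (2.1 equiv), MOMCl (2.0 equiv), DMF, 0 °C → rt; chromatography
Reagents that add atoms: chloromethyl methyl ether, COCCl
Why: Williamson-type O-alkylation of the sodium phenoxide by the hard chloromethyl ether should stop mainly at the bis-acetal with two equivalents, the mono- and tris-ethers being separated and recycled.

**Step 2**
Reactants: 3 3,5-bis(methoxymethoxy)phenol
Product: 4 3,5-bis(methoxymethoxy)phenyl N-(propan-2-yl)carbamate
Conditions: i-PrNCO, Et3N (cat.), CH2Cl2, rt
Reagents that add atoms: isopropyl isocyanate, CC(C)N=C=O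
Why: amine-catalysed addition of a phenol to an isocyanate (carbamoylation) should be clean, since the acetals are inert to base.

**Step 3**
Reactants: 4 3,5-bis(methoxymethoxy)phenyl N-(propan-2-yl)carbamate
Product: 8 3,5-bis(methoxymethoxy)-2-(trimethylsilyl)phenyl N-(propan-2-yl)carbamate, via N-silyl carbamate 5 (not isolated), via aryllithium 6 (not isolated), via N-silyl arylsilane 7 (not isolated)
Conditions: TBSOTf, TMEDA, Et2O, 0 °C → rt; n-BuLi, TMEDA, −78 °C; TMSCl, −78 °C → rt; cold aq. NaHSO4 (short contact)
Reagents that add atoms: chlorotrimethylsilane, C[Si](C)(C)Cl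
Why: carbamate-directed ortho metalation, with the N–H masked in the flask as the N-silyl derivative so that it cannot fragment to isocyanate, should occur at −78 °C at the carbon flanked by the carbamate and an acetal oxygen (C2, identical with C6 by symmetry) and not at C4 between the two weaker acetal directors, and TMSCl traps the aryllithium before the N–Si bond is hydrolysed on work-up.

**Step 4**
Reactants: 8 3,5-bis(methoxymethoxy)-2-(trimethylsilyl)phenyl N-(propan-2-yl)carbamate
Product: 10 3,5-bis(methoxymethoxy)-2-(trimethylsilyl)phenyl trifluoromethanesulfonate, via silylphenol 9 (not isolated)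
Conditions: Et2NH, DBU, MeCN, 40 °C; then PhNTf2, rt
Reagents that add atoms: N-phenylbis(trifluoromethanesulfonimide), O=S(=O)(N(c1ccccc1)S(=O)(=O)C(F)(F)F)C(F)(F)F
Why: base-induced E1cB loss of isopropyl isocyanate from the N-monoalkyl carbamate (scavenged by Et2NH as the urea) frees the phenoxide, which PhNTf2 triflates in the same flask, the standard carbamate-to-triflate exchange for ortho-silylaryl triflates.

**Step 5**
Reactants: 10 3,5-bis(methoxymethoxy)-2-(trimethylsilyl)phenyl trifluoromethanesulfonate; 11 3-methylbut-2-enal
Product: 15 5,7-bis(methoxymethoxy)-2,2-dimethyl-2H-chromene, via aryne 12 (not isolated), via benzoxete 13 (not isolated), via ortho-quinone methide 14 (not isolated)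
Conditions: CsF (3 equiv), 11 (3 equiv), MeCN, rt → 50 °C, slow addition of 10
Reagents that add atoms: none
Why: Fluoride attacks silicon and triflate leaves to give aryne 12; the carbonyl oxygen of 11 adds to the aryne carbon remote from the C3 acetal oxygen, the aryl anion formed at C2 closes on the carbonyl carbon (formal [2+2]) to benzoxete 13, and this opens in a four-electron electrocyclic step to ortho-quinone methide 14. The closest known reaction type is the insertion of arynes into the C=O bond of aldehydes and formamides, which with α,β-unsaturated aldehydes ends in 2H-chromenes. The pyran ring closes by thermal disrotatory oxa-6π electrocyclisation of 14, forming O1–C2, while C8a–O1 and C4a–C4 come from the [2+2] event. No stereocentre remains, because the benzoxete carbon becomes sp2 and C2 carries two methyl groups. The step needs regioselective addition to the unsymmetrical aryne, secured by the inductively withdrawing acetal oxygen at C3, which polarises the triple bond and stabilises the C2 anion; it also needs C=O addition to win over [4+2] addition across the enal or an ene reaction, which the β,β-dimethyl substitution favours by shielding the alkene terminus. Slow aryne generation in an excess of 11 should suppress capture of 14 by a second aryne.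

**Step 6**
Reactants: 15 5,7-bis(methoxymethoxy)-2,2-dimethyl-2H-chromene
Product: 18 1-[5,7-bis(methoxymethoxy)-2,2-dimethyl-2H-chromen-6-yl]-2-methylpropan-1-one, via 6-lithiochromene 16 (not isolated), via lithium hemiaminal 17 (not isolated)
Conditions: n-BuLi, THF, 0 °C; then i-PrC(O)N(OMe)Me, −78 → 0 °C; aq. NH4Cl
Reagents that add atoms: N-methoxy-N-methyl-2-methylpropanamide, CC(C)C(=O)N(C)OC
Why: directed ortho metalation under equilibrating conditions should favour the C6 aryllithium, chelated by both flanking acetals, over the C8 anion that has one acetal and the ring oxygen, and the Weinreb ketone synthesis then gives a stable chelate that releases the ketone only on quench, so no tertiary alcohol can form.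

**Step 7**
Reactants: 18 1-[5,7-bis(methoxymethoxy)-2,2-dimethyl-2H-chromen-6-yl]-2-methylpropan-1-one
Product: 21 1-(5,7-dihydroxy-2,2-dimethyl-2H-chromen-6-yl)-2-methylpropan-1-one, via 7-acetal phenol 19 (not isolated), via 5-acetal phenol 20 (not isolated)
Conditions: 3 M aq. HCl, MeOH, 45 °C
Reagents that add atoms: none
Why: acid-catalysed transacetalisation of aryl methoxymethyl ethers to dimethoxymethane in methanol is routine, and the 2,2-dimethylpyran double bond should tolerate dilute acid at moderate temperature.

**Step 8**
Reactants: 1 phloroglucinol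
Product: 22 2-methyl-1-(2,4,6-trihydroxyphenyl)propan-1-one
Conditions: i-PrCOCl, AlCl3 (3.5 equiv), PhNO2/CH2Cl2, 0 → 50 °C; ice/aq. HCl
Reagents that add atoms: isobutyryl chloride, CC(C)C(Cl)=O
Why: Friedel–Crafts C-acylation of the highly nucleophilic triol should stop after one acyl group because the chelated aryl ketone is deactivated.

**Step 9**
Reactants: 22 2-methyl-1-(2,4,6-trihydroxyphenyl)propan-1-one
Product: 24 3,5-dihydroxy-4,4-dimethyl-2-(2-methylpropanoyl)cyclohexa-2,5-dien-1-one, via C-methyl ketone 23 (not isolated)
Conditions: NaOMe (4 equiv), MeI (2.2 equiv), MeOH, 0 °C → rt; aq. HCl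
Reagents that add atoms: iodomethane, CI
Why: C-alkylation of the acylphloroglucinol polyanion is the established entry to acylfilicinic acids, the mono-methyl phenolate 23 reacting again preferentially at its methylated carbon (dearomatising geminal dimethylation), with under- and over-methylated material removed by chromatography.

**Step 10**
Reactants: 24 3,5-dihydroxy-4,4-dimethyl-2-(2-methylpropanoyl)cyclohexa-2,5-dien-1-one; 21 1-(5,7-dihydroxy-2,2-dimethyl-2H-chromen-6-yl)-2-methylpropan-1-one
Product: 27 3,5-dihydroxy-6-{[5,7-dihydroxy-2,2-dimethyl-6-(2-methylpropanoyl)-2H-chromen-8-yl]methyl}-4,4-dimethyl-2-(2-methylpropanoyl)cyclohexa-2,5-dien-1-one, via hydroxymethyl triketone 25 (not isolated), via methylidene triketone 26 (not isolated)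
Conditions: 24 (1.5 equiv), 37 % aq. HCHO (1.1 equiv), 1 % aq. KOH, 0 °C → rt; then dil. HCl
Reagents that add atoms: formaldehyde, C=O
Why: Knoevenagel condensation of the cyclic β-triketone with formaldehyde gives enone 26, to which C8 of the phenolate of 21, its only unsubstituted ring carbon, adds in a Michael reaction (the classical formaldehyde coupling of acylphloroglucinols), a modest excess of 24 pushing 21 into the mixed dimer while the symmetrical dimer of 24 is separated.

**Compound list**
1 | phloroglucinol (benzene-1,3,5-triol) | Oc1cc(O)cc(O)c1 | starting material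
2 | 5-(methoxymethoxy)benzene-1,3-diol | COCOc1cc(O)cc(O)c1 | intermediate (not isolated)
3 | 3,5-bis(methoxymethoxy)phenol | COCOc1cc(O)cc(OCOC)c1 | intermediate
4 | 3,5-bis(methoxymethoxy)phenyl N-(propan-2-yl)carbamate | COCOc1cc(OCOC)cc(OC(=O)NC(C)C)c1 | intermediate
5 | 3,5-bis(methoxymethoxy)phenyl N-[tert-butyl(dimethyl)silyl]-N-(propan-2-yl)carbamate | COCOc1cc(OCOC)cc(OC(=O)N(C(C)C)[Si](C)(C)C(C)(C)C)c1 | intermediate (not isolated)
6 | 2-lithio derivative of 5 (lithium between the carbamate and an acetal oxygen) | COCOc1cc(OCOC)c([Li])c(OC(=O)N(C(C)C)[Si](C)(C)C(C)(C)C)c1 | intermediate (not isolated)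
7 | 3,5-bis(methoxymethoxy)-2-(trimethylsilyl)phenyl N-[tert-butyl(dimethyl)silyl]-N-(propan-2-yl)carbamate | COCOc1cc(OCOC)c([Si](C)(C)C)c(OC(=O)N(C(C)C)[Si](C)(C)C(C)(C)C)c1 | intermediate (not isolated)
8 | 3,5-bis(methoxymethoxy)-2-(trimethylsilyl)phenyl N-(propan-2-yl)carbamate | COCOc1cc(OCOC)c([Si](C)(C)C)c(OC(=O)NC(C)C)c1 | intermediate
9 | 3,5-bis(methoxymethoxy)-2-(trimethylsilyl)phenol | COCOc1cc(O)c([Si](C)(C)C)c(OCOC)c1 | intermediate (not isolated)
10 | 3,5-bis(methoxymethoxy)-2-(trimethylsilyl)phenyl trifluoromethanesulfonate | COCOc1cc(OCOC)c([Si](C)(C)C)c(OS(=O)(=O)C(F)(F)F)c1 | intermediate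
11 | 3-methylbut-2-enal | CC(C)=CC=O | starting material
12 | 3,5-bis(methoxymethoxy)benzyne (1,2-didehydro-3,5-bis(methoxymethoxy)benzene) | COCOC1=CC(OCOC)=CC#C1 | intermediate (not isolated)
13 | 3,5-bis(methoxymethoxy)-2-(2-methylprop-1-en-1-yl)-2H-1-benzoxete (racemic) | COCOc1cc(OCOC)c2C(C=C(C)C)Oc2c1 | intermediate (not isolated)
14 | 3,5-bis(methoxymethoxy)-6-(3-methylbut-2-en-1-ylidene)cyclohexa-2,4-dien-1-one (exocyclic alkene geometry not fixed) | COCOC1=CC(=O)C(=CC=C(C)C)C(OCOC)=C1 | intermediate (not isolated)
15 | 5,7-bis(methoxymethoxy)-2,2-dimethyl-2H-chromene | COCOc1cc(OCOC)c2C=CC(C)(C)Oc2c1 | intermediate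
16 | [5,7-bis(methoxymethoxy)-2,2-dimethyl-2H-chromen-6-yl]lithium | COCOc1cc2OC(C)(C)C=Cc2c(OCOC)c1[Li] | intermediate (not isolated)
17 | lithium 1-[5,7-bis(methoxymethoxy)-2,2-dimethyl-2H-chromen-6-yl]-1-[methoxy(methyl)amino]-2-methylpropan-1-olate (racemic) | COCOc1cc2OC(C)(C)C=Cc2c(OCOC)c1C(O[Li])(C(C)C)N(C)OC | intermediate (not isolated)
18 | 1-[5,7-bis(methoxymethoxy)-2,2-dimethyl-2H-chromen-6-yl]-2-methylpropan-1-one | COCOc1cc2OC(C)(C)C=Cc2c(OCOC)c1C(=O)C(C)C | intermediate
19 | 1-[5-hydroxy-7-(methoxymethoxy)-2,2-dimethyl-2H-chromen-6-yl]-2-methylpropan-1-one | COCOc1cc2OC(C)(C)C=Cc2c(O)c1C(=O)C(C)C | intermediate (not isolated)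
20 | 1-[7-hydroxy-5-(methoxymethoxy)-2,2-dimethyl-2H-chromen-6-yl]-2-methylpropan-1-one | Oc1cc2OC(C)(C)C=Cc2c(OCOC)c1C(=O)C(C)C | intermediate (not isolated)
21 | 1-(5,7-dihydroxy-2,2-dimethyl-2H-chromen-6-yl)-2-methylpropan-1-one | CC(C)C(=O)c1c(O)cc2OC(C)(C)C=Cc2c1O | intermediate
22 | 2-methyl-1-(2,4,6-trihydroxyphenyl)propan-1-one | CC(C)C(=O)c1c(O)cc(O)cc1O | intermediate
23 | 2-methyl-1-(2,4,6-trihydroxy-3-methylphenyl)propan-1-one | CC(C)C(=O)c1c(O)cc(O)c(C)c1O | intermediate (not isolated)
24 | 3,5-dihydroxy-4,4-dimethyl-2-(2-methylpropanoyl)cyclohexa-2,5-dien-1-one (isobutyrylfilicinic acid) | CC(C)C(=O)C1=C(O)C(C)(C)C(O)=CC1=O | intermediate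
25 | 3,5-dihydroxy-6-(hydroxymethyl)-4,4-dimethyl-2-(2-methylpropanoyl)cyclohexa-2,5-dien-1-one | CC(C)C(=O)C1=C(O)C(C)(C)C(O)=C(CO)C1=O | intermediate (not isolated)
26 | 5-hydroxy-6,6-dimethyl-2-methylidene-4-(2-methylpropanoyl)cyclohex-4-ene-1,3-dione | CC(C)C(=O)C1=C(O)C(C)(C)C(=O)C(=C)C1=O | intermediate (not isolated)
27 | 3,5-dihydroxy-6-{[5,7-dihydroxy-2,2-dimethyl-6-(2-methylpropanoyl)-2H-chromen-8-yl]methyl}-4,4-dimethyl-2-(2-methylpropanoyl)cyclohexa-2,5-dien-1-one | CC(C)C(=O)C1=C(O)C(C)(C)C(O)=C(Cc2c(O)c(C(=O)C(C)C)c(O)c3c2OC(C)(C)C=C3)C1=O | target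

**Step count**
Total: 10 steps. Longest linear sequence: 8 steps (steps 1–7, then step 10). The ring A branch (steps 8 and 9) joins at step 10.

**Steps most likely to fail**

Step 5. The aryne may be diverted before the carbonyl captures it: by an ene reaction with the allylic C–H bonds of 11, by fluoride-induced γ-deprotonation of 11 followed by arylation of the dienolate, or by addition of a second aryne to quinone methide 14; the electron-rich aryne may also add with reduced regiocontrol. The fallback sets out from phenol 3 and condenses it with 11 under ethylenediammonium diacetate catalysis in refluxing toluene. This is a Knoevenagel-type ortho-alkylation that dehydrates to the same quinone methide 14 and closes by oxa-6π electrocyclisation. Both ortho positions of 3 are equivalent, so only 15 can form, and the route is rejoined at 15. No compound outside the list arises (F0).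

Step 6. Metalation may take place partly or mainly at C8, between the C7 acetal and the ring oxygen, which would place the acyl group on the wrong carbon. The fallback sets out from 15 and blocks C8 first. Electrophilic bromination with NBS in CH2Cl2 at −78 °C should go to the less hindered C8 and give 8-bromo-5,7-bis(methoxymethoxy)-2,2-dimethyl-2H-chromene F1. Bromine–lithium exchange with n-BuLi at −78 °C and quench with TMSCl gives [5,7-bis(methoxymethoxy)-2,2-dimethyl-2H-chromen-8-yl]trimethylsilane F2. C6 is now the only ring hydrogen, so n-BuLi in THF at 0 °C followed by the same Weinreb amide gives 1-[5,7-bis(methoxymethoxy)-2,2-dimethyl-8-(trimethylsilyl)-2H-chromen-6-yl]-2-methylpropan-1-one F3. HCl in methanol then cleaves both acetals and removes the silyl group by ipso-protodesilylation of the electron-rich ring, rejoining the route at 21.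

Step 10. Because one methylene donor serves both partners, statistical homo-coupling (two molecules of 24, or two of 21) may consume the material and leave little mixed dimer. The fallback sets out from 21 and makes the bridge carbon part of ring B before ring A is added. A phenolic Mannich reaction (40 % aq. Me2NH, 37 % aq. HCHO, EtOH, rt) at C8, the only free ring position, gives 1-{8-[(dimethylamino)methyl]-5,7-dihydroxy-2,2-dimethyl-2H-chromen-6-yl}-2-methylpropan-1-one F4. Heating F4 with 24 in dioxane at 90 °C expels dimethylamine to form the ortho-quinone methide of ring B, and the triketone enol adds to it in a conjugate fashion. No free formaldehyde is present, so neither symmetrical dimer can form, and the route is rejoined at 27.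

**Further compounds**
F0 | step 5 | none | none
F1 | step 6 | 8-bromo-5,7-bis(methoxymethoxy)-2,2-dimethyl-2H-chromene | COCOc1cc(OCOC)c2C=CC(C)(C)Oc2c1Br
F2 | step 6 | [5,7-bis(methoxymethoxy)-2,2-dimethyl-2H-chromen-8-yl]trimethylsilane | COCOc1cc(OCOC)c2C=CC(C)(C)Oc2c1[Si](C)(C)C
F3 | step 6 | 1-[5,7-bis(methoxymethoxy)-2,2-dimethyl-8-(trimethylsilyl)-2H-chromen-6-yl]-2-methylpropan-1-one | COCOc1c(C(=O)C(C)C)c(OCOC)c2C=CC(C)(C)Oc2c1[Si](C)(C)C
F4 | step 10 | 1-{8-[(dimethylamino)methyl]-5,7-dihydroxy-2,2-dimethyl-2H-chromen-6-yl}-2-methylpropan-1-one | CC(C)C(=O)c1c(O)c(CN(C)C)c2OC(C)(C)C=Cc2c1O
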